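A fraction of the charge per minute was the unit I reckoned in, since the east flask, the one asked about, ran on a nearly straight line.

all flasks: left-handed substrate 0.20 M; right-handed substrate 0.20 M; catalyst 15 mol%
- east: solid reagent 1 equiv; the very flask that is asked about, followed so far
- flask: solid reagent 1.00 equiv; time 5.0 min

east run (percent of the left-handed substrate and right-handed substrate together charged)

| time / s | left-handed substrate / % | right-handed substrate / % | left-handed product / % |
|---|---|---|---|
| 20.0 | 49.7 | 50.1 | 0 |
| 40.0 | 47.8 | 50.1 | 1.2 |
| 60.0 | 48.2 | 48.8 | 2.6 |
| 80.0 | 47.0 | 49.5 | 2.6 |
| 90.0 | 46.7 | 49.4 | 4.0 |
| 120 | 45.2 | 49.0 | 4.4 |

(readings scatter by 0.5 percentage points)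

- catalyst is single-handed; left-handed substrate and right-handed substrate are mirror images of each other, charged as a racemate, each of them at the stated concentration
- solid, in amounts per volume of the solution: solid reagent
- at the start none of the solid reagent is in solution
- an excess is the difference of the two amounts in percent of their sum
- an excess is below zero if the other one leads

* part of the left-handed substrate and right-handed substrate charged together that has reacted at 5.0 min
* excess of left-handed product over right-handed product in the product at 5.0 min
* excess of right-handed substrate over left-handed substrate among what is left of the two at 5.0 min

I built the flask up one process at a time. I took the main step first, left-handed substrate to left-handed product. By 120 s the left-handed substrate read 45.2%, so it was falling by 0.0240 min⁻¹ of the charge.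

Then I added the right-handed substrate, which read 49.0%. Its loss of 0.00500 min⁻¹ was slower. The two together give the consumption rate, the part of both substrates gone per minute, 0.0290 min⁻¹. It is a reading, and each reading behind it scatters by 0.5 percentage points. The same two losses give an excess of left-handed product of 65.5%, which is noisier still.

Last came the solid reagent. If one solid reagent goes with one substrate, its charge answers to half of both substrates, and I reckoned that at this rate it lasts 17.2 min, longer than the 5.0 min asked. So I kept the straight line and committed to 14.5% reacted.

The forecast gave 13% reacted, below my figure, with excesses of 64% in the product and 9.6% in the substrate. Its ground was that “dissolution of the reagent sets the total rate”.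

The flask gave 14.2% reacted, 70.8% in the product and 11.7% in the substrate.

    partner + catalyst + left-handed substrate → catalyst + left-handed product (k = 6.10 M⁻² s⁻¹)
    partner + catalyst + right-handed substrate → catalyst + right-handed product (k = 0.930 M⁻² s⁻¹)
    solid reagent ⇌ partner, rate k3*(cs3 - [partner]) while solid is left; crystals form when [partner] > cs3 (solubility = 9.10 mM, k = 0.0510 s⁻¹)

At 5.00 min the east flask made partner 1.01 times faster than it used it, close to a steady state, with partner at 0.00550 M, below its solubility of 9.1 mM. Its consumption rate over the run was 0.0284 min⁻¹. At 5.00 min the neighbour flask with 38 mol% of catalyst had partner at 0.00374 M. Its consumption rate over the same time was 0.0429 min⁻¹, which is 1.52 times the east flask's, for 2.53 times the catalyst.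

The numbers in the tables were computed with made-up constants; scatter was added.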